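**Plan**

- Retrosynthesis: the 5-OH is released last from a 5-OMe. The 3-OMe is traced through the flavonol to the C2=C3 bond of 5,6,7,8-tetramethoxyflavone. The pyranone is then cut at C4a–C4, C4–C3 and O1–C2 into 2-iodo-4,5,6-trimethoxybenzene-1,3-diol, carbon monoxide and phenylacetylene.
- Enabling feature: C4 is a single carbon bridging C4a of ring A and the C3–C2(Ph) pair, which maps onto CO plus a terminal alkyne. Ring A is hexasubstituted and mirror-symmetric about the C–I carbon, so the two flanking hydroxyls are equivalent: one becomes O1, the other the 5-OH.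
- Forward order: ring A is completed on 1,2,3-trimethoxybenzene (bromination at C4/C6, borylation–oxidation, iodination of the last C–H). Ring C is closed in one carbonylative annulation that also brings in ring B. C3 is oxygenated afterwards by epoxidation while the 5-OH is masked as its methyl ether.
- Stereochemistry: the target has no stereocentre or other stereogenic element. The only stereocentres on the route sit in a racemic epoxide that is not isolated, and they are erased on ring opening.

Key step: step 5

Remark: since the target is achiral, the request for a single enantiomer is read as the single constitution drawn; no asymmetric step is needed.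

**Route**

Step 1
Reactants: 1 1,2,3-trimethoxybenzene
Product: 2 1,5-dibromo-2,3,4-trimethoxybenzene
Conditions: NBS (2.2 equiv), MeCN, 0 °C → 60 °C
Reagents that add atoms: N-bromosuccinimide, O=C1CCC(=O)N1Br
Why: Electrophilic aromatic bromination; C4 and C6 are each ortho to one outer methoxy and para to the other, whereas C5 is only para to the twisted central methoxy, so both bromines should enter at the two positions flanking the ring hydrogen that is kept.

Step 2
Reactants: 2 1,5-dibromo-2,3,4-trimethoxybenzene
Product: 3 2,2'-(4,5,6-trimethoxy-1,3-phenylene)bis(4,4,5,5-tetramethyl-1,3,2-dioxaborolane)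
Conditions: B2pin2 (2.6 equiv), PdCl2(dppf)·CH2Cl2 (5 mol%), KOAc (6 equiv), 1,4-dioxane, 90 °C
Reagents that add atoms: bis(pinacolato)diboron, CC1(C)OB(OC1(C)C)B1OC(C)(C)C(C)(C)O1
Why: Miyaura borylation; both C–Br bonds of the neutral arene undergo oxidative addition and acetate-mediated transmetalation with the diboron, and converting both halides before any phenol is unmasked avoids having to activate an electron-rich bromophenoxide.

Step 3
Reactants: 3 2,2'-(4,5,6-trimethoxy-1,3-phenylene)bis(4,4,5,5-tetramethyl-1,3,2-dioxaborolane)
Product: 4 4,5,6-trimethoxybenzene-1,3-diol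
Conditions: 30% aq. H2O2, NaOH, THF/H2O, 0 °C, Ar; then Na2S2O3, dil. HCl
Reagents that add atoms: hydrogen peroxide, OO
Why: Hydroperoxide oxidation of arylboronates; peroxide adds to boron, the aryl group migrates from boron to oxygen and the borate hydrolyses, so both phenols appear ipso to the former C–B bonds, while low temperature, exclusion of air and a reductive acidic quench protect the electron-rich resorcinol.

Step 4
Reactants: 4 4,5,6-trimethoxybenzene-1,3-diol
Product: 5 2-iodo-4,5,6-trimethoxybenzene-1,3-diol
Conditions: I2 (1.05 equiv), NaHCO3, THF/H2O, 0 °C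
Reagents that add atoms: iodine, II
Why: Electrophilic aromatic iodination; the one remaining ring C–H lies ortho to both hydroxyls, so iodine under bicarbonate buffering should enter there without the oxidising or acidic conditions that would degrade the ring or reverse the iodination.

Step 5
Reactants: 5 2-iodo-4,5,6-trimethoxybenzene-1,3-diol; 6 phenylacetylene; 7 carbon monoxide
Product: 10 5-hydroxy-6,7,8-trimethoxyflavone, via aryl ynone 8 (not isolated), via diethylamino enaminone 9 (not isolated)
Conditions: PdCl2(dppf) (5 mol%), Et2NH (solvent), CO (20 bar), 6 (1.5 equiv), 120 °C, autoclave, copper-free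
Reagents that add atoms: none
Why: Palladium(0) inserts into the C–I bond of 5, CO insertion gives an aroyl–palladium(II) species, and amine-assisted alkynyl transfer from 6 followed by reductive elimination delivers ynone 8, forming C4a–C4 and C4–C3. Diethylamine then adds to the ynone in a conjugate sense to give enaminone 9, and a flanking phenol attacks the β-carbon in a 6-endo-trig addition–elimination that expels the amine, forms O1–C2 and closes the pyranone ring C. The closest known reaction type is the palladium-catalysed carbonylative Sonogashira annulation of ortho-iodophenols with terminal alkynes in secondary amines to give flavones. No stereocentre is created. Carbonylative coupling is favoured over direct alkynylation (which would lead on to a benzofuran) by the CO pressure and the absence of copper, and 6-endo closure is favoured over 5-exo closure to an aurone because the amine converts the ynone into the enaminone before the phenol attacks. Which hydroxyl cyclises is immaterial because the mirror plane through the C–I carbon makes them equivalent, the other one remaining as the chelated 5-OH, and the hexasubstituted ring offers no C–H for side reactions.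

Step 6
Reactants: 10 5-hydroxy-6,7,8-trimethoxyflavone
Product: 11 5,6,7,8-tetramethoxyflavone
Conditions: MeI (5 equiv), K2CO3, DMF, 50 °C
Reagents that add atoms: iodomethane, CI
Why: Williamson O-methylation; the chelated peri-hydroxyl is the only acidic group and is alkylated under mildly forcing carbonate conditions, which caps the para-methoxyphenol unit that a dioxirane would otherwise oxidise in the next step.

Step 7
Reactants: 11 5,6,7,8-tetramethoxyflavone
Product: 13 3-hydroxy-5,6,7,8-tetramethoxyflavone, via flavone 2,3-epoxide 12 (not isolated)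
Conditions: DMDO (ca. 0.07 M in acetone, 3 equiv), CH2Cl2, 0 °C → rt; evaporate; TsOH·H2O (cat.), CH2Cl2, rt
Reagents that add atoms: dimethyldioxirane, CC1(C)OO1
Why: Electrophilic dioxirane epoxidation of the enol-ether C2=C3 bond gives the racemic cis-fused epoxide, whose acid-catalysed opening at C2 (cation stabilised by O1 and the phenyl group) and loss of H-3 restores the pyranone as the flavonol and erases both transient stereocentres, while the fully methylated A ring keeps the oxidant on ring C.

Step 8
Reactants: 13 3-hydroxy-5,6,7,8-tetramethoxyflavone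
Product: 14 3,5,6,7,8-pentamethoxyflavone
Conditions: MeI (3 equiv), K2CO3, acetone, reflux
Reagents that add atoms: iodomethane, CI
Why: Williamson O-methylation of the acidic enolic 3-hydroxyl, the only free OH in 13.

Step 9
Reactants: 14 3,5,6,7,8-pentamethoxyflavone
Product: 16 5-hydroxy-3,6,7,8-tetramethoxyflavone, via dichloroboron chelate 15 (not isolated)
Conditions: BCl3 (1 M in CH2Cl2, 1.5 equiv), CH2Cl2, −78 → 0 °C; then H2O
Reagents that add atoms: none
Why: Chelation-controlled Lewis-acid ether cleavage; boron bound to the C4 carbonyl reaches the peri 5-methoxy oxygen through a six-membered chelate and chloride removes that methyl group, whereas the 3-methoxy (strained five-membered chelate) and the 6-, 7- and 8-methoxy groups (no carbonyl assistance) should survive at low temperature with near-stoichiometric reagent, and water then hydrolyses the boron chelate to the hydrogen-bonded 5-OH.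

**Compound list**

1 | 1,2,3-trimethoxybenzene | COc1cccc(OC)c1OC | starting material
2 | 1,5-dibromo-2,3,4-trimethoxybenzene | COc1c(Br)cc(Br)c(OC)c1OC | intermediate
3 | 2,2'-(4,5,6-trimethoxy-1,3-phenylene)bis(4,4,5,5-tetramethyl-1,3,2-dioxaborolane) | COc1c(B2OC(C)(C)C(C)(C)O2)cc(B2OC(C)(C)C(C)(C)O2)c(OC)c1OC | intermediate
4 | 4,5,6-trimethoxybenzene-1,3-diol | COc1c(O)cc(O)c(OC)c1OC | intermediate
5 | 2-iodo-4,5,6-trimethoxybenzene-1,3-diol | COc1c(O)c(I)c(O)c(OC)c1OC | intermediate
6 | phenylacetylene | C#Cc1ccccc1 | starting material
7 | carbon monoxide | [C-]#[O+] | starting material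
8 | 1-(2,6-dihydroxy-3,4,5-trimethoxyphenyl)-3-phenylprop-2-yn-1-one (aryl ynone, formed in situ) | O=C(C#Cc1ccccc1)c1c(O)c(OC)c(OC)c(OC)c1O | intermediate
9 | (E)-3-(diethylamino)-1-(2,6-dihydroxy-3,4,5-trimethoxyphenyl)-3-phenylprop-2-en-1-one (enaminone, formed in situ; drawn E, either geometry cyclises) | CCN(CC)/C(c1ccccc1)=C/C(=O)c1c(O)c(OC)c(OC)c(OC)c1O | intermediate
10 | 5-hydroxy-6,7,8-trimethoxyflavone (5-hydroxy-6,7,8-trimethoxy-2-phenyl-4H-chromen-4-one) | COc1c(OC)c(O)c2c(=O)cc(-c3ccccc3)oc2c1OC | intermediate
11 | 5,6,7,8-tetramethoxyflavone | COc1c(OC)c(OC)c2c(=O)cc(-c3ccccc3)oc2c1OC | intermediate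
12 | 2,3-epoxy-5,6,7,8-tetramethoxyflavanone (racemic, formed in situ; oxirane cis-fused to the pyranone, phenyl at C2 and H at C3 on the face opposite the oxirane oxygen; the 2S,3R enantiomer is drawn) | O=C1[C@H]2O[C@@]2(c3ccccc3)Oc3c(OC)c(OC)c(OC)c(OC)c31 | intermediate
13 | 3-hydroxy-5,6,7,8-tetramethoxyflavone | COc1c(OC)c(OC)c2c(=O)c(O)c(-c3ccccc3)oc2c1OC | intermediate
14 | 3,5,6,7,8-pentamethoxyflavone | COc1c(OC)c(OC)c2c(=O)c(OC)c(-c3ccccc3)oc2c1OC | intermediate
15 | 5-(dichloroboryloxy)-3,6,7,8-tetramethoxyflavone (boron also coordinated by the C4 carbonyl, formed in situ) | COc1c(OC)c(OB(Cl)Cl)c2c(=O)c(OC)c(-c3ccccc3)oc2c1OC | intermediate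
16 | 5-hydroxy-3,6,7,8-tetramethoxyflavone (achiral) | COc1c(OC)c(O)c2c(=O)c(OC)c(-c3ccccc3)oc2c1OC | target

**Step count**

Total step count: 9. Longest linear sequence: 9 steps, from 1 to 16.

**Steps most likely to fail**

Step 5. The electron-rich iodoresorcinol may lose iodine in the hot amine before oxidative addition is productive. Coupling may also outrun CO uptake and continue by 5-endo closure to a benzofuran, or the amine may capture the aroyl–palladium species as an amide. The fallback forms the same pyranone without palladium and sets out from diol 4. Friedel–Crafts C-acylation of 4 at its single free ring carbon with cinnamoyl chloride (BF3·OEt2, 80 °C) should give (E)-2',6'-dihydroxy-3',4',5'-trimethoxychalcone F1. Oxidative cyclisation of F1 with catalytic iodine in DMSO at 130 °C (oxa-Michael closure to the flavanone, then dehydrogenation with DMSO as terminal oxidant) should give 5-hydroxy-6,7,8-trimethoxyflavone, where the route is rejoined at 10.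

Step 7. Epoxidation of the electron-poor enol-ether bond may be slow enough that the dioxirane begins to oxidise ring A, or the flavonol may be over-oxidised to ring-cleaved products. The fallback replaces oxygen transfer by deprotonation and sets out from 11. LDA in THF at −78 °C removes H-3, the only acidic sp2 C–H, to give 3-lithio-5,6,7,8-tetramethoxyflavone F2. Trimethyl borate converts F2 into dimethyl (5,6,7,8-tetramethoxy-4-oxo-2-phenyl-4H-chromen-3-yl)boronate F3. Oxidation of F3 in the same flask with H2O2/AcOH should give the flavonol, rejoining the route at 13.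

Step 9. Chemoselectivity of the ether cleavage may be lost, with the boron chelate going on to activate the neighbouring 6-methoxy group or the 3-methoxy group being cleaved alongside the 5-methoxy group. The fallback avoids any selective demethylation by using a hydrogenolysable protecting group, and sets out from 10. Benzylation (BnBr, K2CO3, DMF, 60 °C) gives 5-benzyloxy-6,7,8-trimethoxyflavone F4. DMDO epoxidation of F4 gives racemic 5-benzyloxy-2,3-epoxy-6,7,8-trimethoxyflavanone F5, which is opened with catalytic TsOH to 5-benzyloxy-3-hydroxy-6,7,8-trimethoxyflavone F6. Methylation of F6 (MeI, K2CO3, acetone) gives 5-benzyloxy-3,6,7,8-tetramethoxyflavone F7. Hydrogenolysis of F7 (H2, Pd/C, EtOAc, rt) should release the 5-OH and arrive directly at the target 16.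

Further compounds
F1 | step 5 | (E)-2',6'-dihydroxy-3',4',5'-trimethoxychalcone | O=C(/C=C/c1ccccc1)c1c(O)c(OC)c(OC)c(OC)c1O
F2 | step 7 | 3-lithio-5,6,7,8-tetramethoxyflavone | [Li]c1c(-c2ccccc2)oc2c(OC)c(OC)c(OC)c(OC)c2c1=O
F3 | step 7 | dimethyl (5,6,7,8-tetramethoxy-4-oxo-2-phenyl-4H-chromen-3-yl)boronate | COB(OC)c1c(-c2ccccc2)oc2c(OC)c(OC)c(OC)c(OC)c2c1=O
F4 | step 9 | 5-benzyloxy-6,7,8-trimethoxyflavone | COc1c(OC)c(OCc3ccccc3)c2c(=O)cc(-c4ccccc4)oc2c1OC
F5 | step 9 | 5-benzyloxy-2,3-epoxy-6,7,8-trimethoxyflavanone (racemic, cis-fused oxirane, 2S,3R enantiomer drawn) | O=C1[C@H]2O[C@@]2(c3ccccc3)Oc3c(OC)c(OC)c(OC)c(OCc4ccccc4)c31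
F6 | step 9 | 5-benzyloxy-3-hydroxy-6,7,8-trimethoxyflavone | COc1c(OC)c(OCc3ccccc3)c2c(=O)c(O)c(-c4ccccc4)oc2c1OC
F7 | step 9 | 5-benzyloxy-3,6,7,8-tetramethoxyflavone | COc1c(OC)c(OCc3ccccc3)c2c(=O)c(OC)c(-c4ccccc4)oc2c1OC
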